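The 14-membered carbocycle (cembrane numbering, C1 = isopropyl-bearing carbon) is disconnected at C6–C7, the centre of its only unfunctionalised trimethylene (C5–C7). It is closed by ring-closing olefin metathesis of two vinyl termini, and the new alkene is then erased with diimide. The key step exploits the C9(O)–C8(CH2OH)–C7 array: an iridium-catalysed carbonyl (hydroxymethyl)allylation sets C8 and leaves C7 as the vinyl group that metathesis needs, while C8 stays non-epimerisable because C9 is still a carbinol. The precursor is an open-chain triene already carrying the cis C3–C4 epoxide (Sharpless) and the E C1=C2 enone (Horner–Wadsworth–Emmons union of a citronellic acid-derived phosphonate with an epoxy aldehyde).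

Key step: step 14

Remark (numbering): C1 = isopropyl-bearing alkene carbon, C2 = alkene CH, C3/C4 = epoxide carbons (methyl on C4), C8 = hydroxymethyl-bearing carbon, C9 and C14 = ketones, C12 = methyl-bearing carbon, C13 = carbinol. On the epoxide C2 and C5 are cis, so it derives from a Z (neryl-type) allylic alcohol.
Remark (form of the target): the open hydroxy diketone of the SMILES is taken as the target, not a hemiketal.
Remark (reagents): diethyl isobutylphosphonate and 4-vinyl-1,3-dioxolan-2-one are taken as purchasable.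

Step 1
Reactants: 1 but-2-yn-1-ol
Product: 3 (2Z)-3-iodobut-2-en-1-ol, via cyclic alkenylaluminate 2 (not isolated)
Conditions: NaAlH2(OCH2CH2OCH3)2, THF, 0 °C to rt; then I2, −78 °C to 0 °C
Reagents that add atoms: iodine, II
Why: Hydroxyl-directed trans-hydroalumination of the propargylic alcohol places aluminium at C3 in a five-membered alkoxyaluminate, and iodinolysis with retention should give the Z-iodide (hydroalumination–iodination).

Step 2
Reactants: 3 (2Z)-3-iodobut-2-en-1-ol
Product: 4 (2Z)-3-methylhexa-2,5-dien-1-ol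
Conditions: allyltributylstannane, Pd(PPh3)4 (5 mol %), CuI, CsF, DMF, 45 °C
Reagents that add atoms: allyltributylstannane, C=CC[Sn](CCCC)(CCCC)CCCC
Why: Stille cross-coupling: oxidative addition of the vinyl iodide to zerovalent palladium and allyl transfer from tin proceed with retention, so the Z-trisubstituted geometry is carried into the skipped dienol.

Step 3
Reactants: 4 (2Z)-3-methylhexa-2,5-dien-1-ol
Product: 5 [(2S,3R)-3-methyl-3-(prop-2-en-1-yl)oxiran-2-yl]methanol
Conditions: Ti(OiPr)4 (10 mol %), L-(+)-diethyl tartrate (12 mol %), tBuOOH, 4 Å molecular sieves, CH2Cl2, −20 °C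
Reagents that add atoms: tert-butyl hydroperoxide, CC(C)(C)OO
Why: Sharpless–Katsuki asymmetric epoxidation touches only the allylic alkene, and the L-(+)-tartrate titanium complex should deliver oxygen to the face that gives the (2S,3R) cis-epoxide (the same sense as for nerol), which fixes C3 and C4.

Step 4
Reactants: 5 [(2S,3R)-3-methyl-3-(prop-2-en-1-yl)oxiran-2-yl]methanol
Product: 6 (2R,3R)-3-methyl-3-(prop-2-en-1-yl)oxirane-2-carbaldehyde
Conditions: Dess–Martin periodinane, NaHCO3, CH2Cl2, 0 °C to rt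
Reagents that add atoms: none
Why: Buffered Dess–Martin oxidation converts the primary alcohol into the aldehyde without touching the epoxide or the terminal alkene, and the epoxide carbon next to the formyl group does not epimerise.

Step 5
Reactants: 7 (R)-citronellic acid
Product: 9 (4S)-4-benzyl-3-[(3R)-3,7-dimethyloct-6-enoyl]-1,3-oxazolidin-2-one, via mixed pivalic anhydride 8 (not isolated)
Conditions: tBuCOCl, Et3N, THF, −20 °C; then (S)-4-benzyl-1,3-oxazolidin-2-one, LiCl, −20 °C to rt
Reagents that add atoms: (S)-4-benzyl-1,3-oxazolidin-2-one, O=C1OC[C@H](Cc2ccccc2)N1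
Why: N-Acylation of the Evans auxiliary through the mixed anhydride occurs at the less hindered carbonyl and leaves the C12 centre, which is β to the carbonyl, untouched.

Step 6
Reactants: 9 (4S)-4-benzyl-3-[(3R)-3,7-dimethyloct-6-enoyl]-1,3-oxazolidin-2-one
Product: 11 (4S)-4-benzyl-3-[(2S,3R)-2-hydroxy-3,7-dimethyloct-6-enoyl]-1,3-oxazolidin-2-one, via sodium enolate 10 (not isolated)
Conditions: NaN(SiMe3)2, THF, −78 °C; then 2-(phenylsulfonyl)-3-phenyloxaziridine, −78 °C; AcOH quench
Reagents that add atoms: 2-(phenylsulfonyl)-3-phenyloxaziridine, O=S(=O)(c1ccccc1)N1OC1c1ccccc1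
Why: Evans-type enolate hydroxylation with the Davis oxaziridine: the chelated sodium Z-enolate is attacked on the face opposite the benzyl group, which should set C13 as S under auxiliary control irrespective of the adjacent C12 methyl.

Step 7
Reactants: 11 (4S)-4-benzyl-3-[(2S,3R)-2-hydroxy-3,7-dimethyloct-6-enoyl]-1,3-oxazolidin-2-one
Product: 12 (2S,3R)-2-hydroxy-N-methoxy-N,3,7-trimethyloct-6-enamide
Conditions: MeNH(OMe)·HCl, AlMe3, CH2Cl2, −15 °C to 0 °C; aqueous Rochelle salt
Reagents that add atoms: N,O-dimethylhydroxylamine hydrochloride, CNOC.Cl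
Why: Weinreb transamidation: the aluminium amide attacks the exocyclic imide carbonyl, assisted by the free α-hydroxyl, and releases the auxiliary without epimerising C13.

Step 8
Reactants: 12 (2S,3R)-2-hydroxy-N-methoxy-N,3,7-trimethyloct-6-enamide
Product: 13 (2S,3R)-N-methoxy-N,3,7-trimethyl-2-(triethylsilyloxy)oct-6-enamide
Conditions: Et3SiCl, imidazole, DMF, 0 °C to rt
Reagents that add atoms: chlorotriethylsilane, CC[Si](Cl)(CC)CC
Why: Silyl ether formation protects the C13 hydroxyl through the carbanion, oxidation and metathesis steps and allows one final desilylation.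

Step 9
Reactants: 13 (2S,3R)-N-methoxy-N,3,7-trimethyl-2-(triethylsilyloxy)oct-6-enamide
Product: 15 (2S,3R)-N-methoxy-N,3-dimethyl-6-oxo-2-(triethylsilyloxy)hexanamide, via ozonide 14 (not isolated)
Conditions: O3, CH2Cl2, −78 °C; then PPh3, −78 °C to rt
Reagents that add atoms: ozone, [O-][O+]=O
Why: Ozonolysis with reductive work-up cleaves the only alkene to the C9 aldehyde, while the Weinreb amide and the silyl ether are inert.

Step 10
Reactants: 15 (2S,3R)-N-methoxy-N,3-dimethyl-6-oxo-2-(triethylsilyloxy)hexanamide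
Product: 16 (2S,3R,6S,7S)-6-hydroxy-7-(hydroxymethyl)-N-methoxy-N,3-dimethyl-2-(triethylsilyloxy)non-8-enamide
Conditions: 4-vinyl-1,3-dioxolan-2-one, [Ir(cod)Cl]2 (2.5 mol %), SEGPHOS (5 mol %, the enantiomer that delivers 8S), 4-cyano-3-nitrobenzoic acid (10 mol %), K3PO4 (cat.), iPrOH (2 equiv), THF, 60 °C
Reagents that add atoms: 4-vinyl-1,3-dioxolan-2-one, C=CC1COC(=O)O1
Why: Iridium-catalysed transfer-hydrogenative carbonyl (hydroxymethyl)allylation: the cyclometalated iridium benzoate ionises the vinyl carbonate with loss of CO2 to an (E)-σ-allyliridium species that adds to the aldehyde through a closed chair transition state, so the anti 2-vinyl-1,3-diol should form with C8 (S) and C9 (S) set by the ligand, not by the remote C12/C13 centres.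

Step 11
Reactants: 16 (2S,3R,6S,7S)-6-hydroxy-7-(hydroxymethyl)-N-methoxy-N,3-dimethyl-2-(triethylsilyloxy)non-8-enamide
Product: 17 (2S,3R,6S,7S)-6-hydroxy-N-methoxy-N,3-dimethyl-2-(triethylsilyloxy)-7-[(triethylsilyloxy)methyl]non-8-enamide
Conditions: Et3SiCl (1.05 equiv), imidazole, CH2Cl2, −78 °C to −40 °C
Reagents that add atoms: chlorotriethylsilane, CC[Si](Cl)(CC)CC
Why: Selective silylation: with one equivalent of silyl chloride at low temperature the primary hydroxyl reacts much faster than the hindered secondary C9 hydroxyl, which is kept free for the later oxidation.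

Step 12
Reactants: 17 (2S,3R,6S,7S)-6-hydroxy-N-methoxy-N,3-dimethyl-2-(triethylsilyloxy)-7-[(triethylsilyloxy)methyl]non-8-enamide
Product: 18 diethyl [(5S,6R,9S,10S)-9-hydroxy-2,6-dimethyl-4-oxo-5-(triethylsilyloxy)-10-[(triethylsilyloxy)methyl]dodec-11-en-3-yl]phosphonate (both C3 epimers)
Conditions: (EtO)2P(O)CH2CH(CH3)2 (3.5 equiv), n-BuLi, THF, −78 °C; then 17, −78 °C to −40 °C; aqueous NH4Cl
Reagents that add atoms: diethyl isobutylphosphonate, CC(C)CP(=O)(OCC)OCC
Why: Claisen-type acylation of the lithiated phosphonate by the Weinreb amide stops at the ketone because of the stable tetrahedral chelate, and the excess carbanion absorbs the C9 hydroxyl proton and the acidic product.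

Step 13
Reactants: 18 diethyl [(5S,6R,9S,10S)-9-hydroxy-2,6-dimethyl-4-oxo-5-(triethylsilyloxy)-10-[(triethylsilyloxy)methyl]dodec-11-en-3-yl]phosphonate; 6 (2R,3R)-3-methyl-3-(prop-2-en-1-yl)oxirane-2-carbaldehyde
Product: 19 open-chain (1E)-epoxy enone triene: (3S,4R)-cis-epoxide, 8S, 9S (free OH), 12R, 13S (OSiEt3), CH2OSiEt3 on C8, terminal vinyl groups at C6 and C7
Conditions: Ba(OH)2 (activated, from Ba(OH)2·8H2O), THF/H2O 40:1, 0 °C to rt
Reagents that add atoms: none
Why: Horner–Wadsworth–Emmons olefination with a mild barium base unites the two fragments; the reversibly formed adduct should collapse to the more stable E-enone (acyl group trans to C3, as in aldol condensations of α-branched carbonyl compounds), and the base leaves the epoxide, the free C9 hydroxyl and the C13 centre intact.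

Step 14
Reactants: 19 open-chain (1E)-epoxy enone triene
Product: 20 macrocyclic diene: (1E,3S,4R,8S,9S,12R,13S)-3,4-epoxy-9-hydroxy-13-(triethylsilyloxy)-19-(triethylsilyloxy)cembra-1,6-dien-14-one (C6=C7 as E/Z mixture)
Conditions: second-generation Grubbs catalyst RuCl2(H2IMes)(PCy3)(=CHPh) (10 mol %), CH2Cl2 (1 mM), 40 °C
Reagents that add atoms: none
Why: The ruthenium alkylidene loads on the unhindered C6 vinyl group and, through metallacyclobutane formation and cycloreversion with the C7 vinyl group, forges C6=C7 with loss of ethene. The closest known reaction type is macrocyclic ring-closing olefin metathesis of an α,ω-diene to a 14-membered carbocycle. The single ring closed is the 14-membered carbocycle, formed end-to-end between two terminal alkenes at about 1 mM so that cyclisation outruns oligomerisation. No stereocentre is created; the only new stereo-element, the C6=C7 geometry, is irrelevant because step 15 saturates it, and C8 cannot epimerise because C9 is still a carbinol. The step needs chemoselectivity for the two monosubstituted alkenes over the trisubstituted, electron-poor, α-branched C1=C2 enone, which such catalysts do not engage, and it needs the chain to fold, which the cis-epoxide and the E-enone of the natural ring favour.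

Step 15
Reactants: 20 macrocyclic diene
Product: 21 (1E,3S,4R,8S,9S,12R,13S)-3,4-epoxy-9-hydroxy-13-(triethylsilyloxy)-19-(triethylsilyloxy)cembr-1-en-14-one
Conditions: 2-nitrobenzenesulfonylhydrazide, Et3N, CH2Cl2, rt
Reagents that add atoms: none
Why: Diimide reduction transfers hydrogen concertedly to the unhindered, unpolarised 1,2-disubstituted C6=C7 bond much faster than to the trisubstituted, conjugated C1=C2 bond and does not touch epoxide, ketone or silyl ethers, so no stereocentre is affected.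

Step 16
Reactants: 21 (1E,3S,4R,8S,9S,12R,13S)-3,4-epoxy-9-hydroxy-13-(triethylsilyloxy)-19-(triethylsilyloxy)cembr-1-en-14-one
Product: 22 (1E,3S,4R,8S,12R,13S)-3,4-epoxy-13-(triethylsilyloxy)-19-(triethylsilyloxy)cembr-1-ene-9,14-dione
Conditions: Dess–Martin periodinane, NaHCO3, CH2Cl2, 0 °C
Reagents that add atoms: none
Why: Dess–Martin oxidation of the only free hydroxyl gives the C9 ketone under buffered, non-basic conditions, so the now α-carbonyl C8 centre and its β-silyloxy group are not exposed to epimerisation or elimination.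

Step 17
Reactants: 22 (1E,3S,4R,8S,12R,13S)-3,4-epoxy-13-(triethylsilyloxy)-19-(triethylsilyloxy)cembr-1-ene-9,14-dione
Product: 23 (1E,3S,4R,8S,12R,13S)-3,4-epoxy-13,19-dihydroxycembr-1-ene-9,14-dione (target)
Conditions: HF·pyridine, pyridine, THF, 0 °C
Reagents that add atoms: none
Why: Desilylation with pyridine-buffered HF·pyridine removes both triethylsilyl ethers under conditions intended to be mild enough for the trisubstituted epoxide, the β-hydroxy ketone and the α-hydroxy ketone, and should give the target.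

Compound list
1 | but-2-yn-1-ol | CC#CCO | starting material
2 | sodium cyclic alkenylaluminate (3-methyl-2,2-bis(2-methoxyethoxy)-2,5-dihydro-1,2-oxaluminol-2-uide) | CC1=CCO[Al-]1(OCCOC)OCCOC.[Na+] | intermediate
3 | (2Z)-3-iodobut-2-en-1-ol | C/C(I)=C/CO | intermediate
4 | (2Z)-3-methylhexa-2,5-dien-1-ol | C/C(CC=C)=C/CO | intermediate
5 | [(2S,3R)-3-methyl-3-(prop-2-en-1-yl)oxiran-2-yl]methanol | OC[C@@H]1O[C@]1(C)CC=C | intermediate
6 | (2R,3R)-3-methyl-3-(prop-2-en-1-yl)oxirane-2-carbaldehyde | O=C[C@@H]1O[C@]1(C)CC=C | intermediate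
7 | (R)-citronellic acid, (3R)-3,7-dimethyloct-6-enoic acid | CC(C)=CCC[C@@H](C)CC(=O)O | starting material
8 | (3R)-3,7-dimethyloct-6-enoic pivalic anhydride | CC(C)=CCC[C@@H](C)CC(=O)OC(=O)C(C)(C)C | intermediate
9 | (4S)-4-benzyl-3-[(3R)-3,7-dimethyloct-6-enoyl]-1,3-oxazolidin-2-one | CC(C)=CCC[C@@H](C)CC(=O)N1[C@@H](Cc2ccccc2)COC1=O | intermediate
10 | sodium (Z)-enolate of 9 | CC(C)=CCC[C@@H](C)/C=C(\[O-])N1[C@@H](Cc2ccccc2)COC1=O.[Na+] | intermediate
11 | (4S)-4-benzyl-3-[(2S,3R)-2-hydroxy-3,7-dimethyloct-6-enoyl]-1,3-oxazolidin-2-one | CC(C)=CCC[C@@H](C)[C@H](O)C(=O)N1[C@@H](Cc2ccccc2)COC1=O | intermediate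
12 | (2S,3R)-2-hydroxy-N-methoxy-N,3,7-trimethyloct-6-enamide | CC(C)=CCC[C@@H](C)[C@H](O)C(=O)N(C)OC | intermediate
13 | (2S,3R)-N-methoxy-N,3,7-trimethyl-2-(triethylsilyloxy)oct-6-enamide | CC(C)=CCC[C@@H](C)[C@H](O[Si](CC)(CC)CC)C(=O)N(C)OC | intermediate
14 | ozonide (1,2,4-trioxolane) of 13 | CC1(C)OOC(CC[C@@H](C)[C@H](O[Si](CC)(CC)CC)C(=O)N(C)OC)O1 | intermediate
15 | (2S,3R)-N-methoxy-N,3-dimethyl-6-oxo-2-(triethylsilyloxy)hexanamide | O=CCC[C@@H](C)[C@H](O[Si](CC)(CC)CC)C(=O)N(C)OC | intermediate
16 | (2S,3R,6S,7S)-6-hydroxy-7-(hydroxymethyl)-N-methoxy-N,3-dimethyl-2-(triethylsilyloxy)non-8-enamide | C=C[C@@H](CO)[C@@H](O)CC[C@@H](C)[C@H](O[Si](CC)(CC)CC)C(=O)N(C)OC | intermediate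
17 | (2S,3R,6S,7S)-6-hydroxy-N-methoxy-N,3-dimethyl-2-(triethylsilyloxy)-7-[(triethylsilyloxy)methyl]non-8-enamide | C=C[C@@H](CO[Si](CC)(CC)CC)[C@@H](O)CC[C@@H](C)[C@H](O[Si](CC)(CC)CC)C(=O)N(C)OC | intermediate
18 | diethyl [(5S,6R,9S,10S)-9-hydroxy-2,6-dimethyl-4-oxo-5-(triethylsilyloxy)-10-[(triethylsilyloxy)methyl]dodec-11-en-3-yl]phosphonate (C3 epimers) | C=C[C@@H](CO[Si](CC)(CC)CC)[C@@H](O)CC[C@@H](C)[C@H](O[Si](CC)(CC)CC)C(=O)C(C(C)C)P(=O)(OCC)OCC | intermediate
19 | open-chain (1E)-epoxy enone triene; (3S,4R)-cis-epoxide, 8S, 9S-OH, 12R, 13S-OSiEt3, C8-CH2OSiEt3, vinyl termini at C6 and C7 | C=C[C@@H](CO[Si](CC)(CC)CC)[C@@H](O)CC[C@@H](C)[C@H](O[Si](CC)(CC)CC)C(=O)/C(C(C)C)=C/[C@@H]1O[C@]1(C)CC=C | intermediate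
20 | (1E,3S,4R,8S,9S,12R,13S)-3,4-epoxy-9-hydroxy-13-(triethylsilyloxy)-19-(triethylsilyloxy)cembra-1,6-dien-14-one (C6=C7 E/Z) | C1=C[C@@H](CO[Si](CC)(CC)CC)[C@@H](O)CC[C@@H](C)[C@H](O[Si](CC)(CC)CC)C(=O)/C(C(C)C)=C/[C@@H]2O[C@]2(C)C1 | intermediate
21 | (1E,3S,4R,8S,9S,12R,13S)-3,4-epoxy-9-hydroxy-13-(triethylsilyloxy)-19-(triethylsilyloxy)cembr-1-en-14-one | C1C[C@@H](CO[Si](CC)(CC)CC)[C@@H](O)CC[C@@H](C)[C@H](O[Si](CC)(CC)CC)C(=O)/C(C(C)C)=C/[C@@H]2O[C@]2(C)C1 | intermediate
22 | (1E,3S,4R,8S,12R,13S)-3,4-epoxy-13-(triethylsilyloxy)-19-(triethylsilyloxy)cembr-1-ene-9,14-dione | C1C[C@@H](CO[Si](CC)(CC)CC)C(=O)CC[C@@H](C)[C@H](O[Si](CC)(CC)CC)C(=O)/C(C(C)C)=C/[C@@H]2O[C@]2(C)C1 | intermediate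
23 | (1E,3S,4R,8S,12R,13S)-3,4-epoxy-13,19-dihydroxycembr-1-ene-9,14-dione | CC(C)/C1=C\[C@@H]2O[C@]2(C)CCC[C@@H](CO)C(=O)CC[C@@H](C)[C@H](O)C1=O | target

Total step count: 17. Longest linear sequence: 13 steps (steps 5 to 17, from 7).

Steps most likely to fail

Step 14. The hindered, allylic C7 vinyl group may engage slowly, so that intermolecular metathesis (oligomerisation) or ruthenium hydride-mediated alkene migration outruns ring closure. The fallback inverts the order of the two fragment unions, so that the same metathesis makes C6–C7 between the fragments and the ring is then closed at C1=C2. It sets out from 5 and 18: cross-metathesis (second-generation Hoveyda–Grubbs catalyst RuCl2(H2IMes)(=CH-C6H4-2-OiPr), excess 5) should give seco-hydroxy phosphonate F1. Diimide (2-nitrobenzenesulfonylhydrazide, Et3N) saturates its only alkene to give dihydro seco-hydroxy phosphonate F2. TEMPO/PhI(OAc)2 oxidises the primary epoxy alcohol selectively to seco-aldehyde phosphonate F3. An intramolecular Horner–Wadsworth–Emmons reaction (Ba(OH)2, THF/H2O, high dilution) then closes the 14-membered ring, and the fallback comes back to the route at 21.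

Step 13. Addition of the hindered α-isopropyl phosphonate anion to the aldehyde may be slow and the E/Z control may erode. The fallback is an aldol–dehydration union that sets out from 17. Silylation (Me3SiCl, imidazole) gives trimethylsilyl ether F4. i-BuMgBr converts the Weinreb amide into isobutyl ketone F5. Enolisation on the isobutyl side with (c-C6H11)2BCl/Et3N gives boron enolate F6, which adds to 6 and after buffered oxidative work-up gives aldol adduct F7 (mixture at C1 and C2, both erased). MsCl/Et3N gives mesylate F8, and DBU-induced E1cB elimination should give the E-enone trimethylsilyl ether F9. Citric acid in MeOH removes the trimethylsilyl group only, and the fallback comes back to the route at 19.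

Step 10. Catalyst control (anti/syn and facial selectivity) may be insufficient on this functionalised aldehyde, or the aldehyde may be reduced by the isopropanol-derived iridium hydride before C–C coupling. The fallback sets C8 with a stoichiometric auxiliary and sets out from 15. The boron dienolate of commercial (R)-4-benzyl-3-[(E)-but-2-enoyl]-1,3-oxazolidin-2-one (Bu2BOTf, Et3N) reacts at its α-carbon in an Evans syn-aldol addition to give α-vinyl aldol adduct F10. This syn relationship corresponds to the anti relationship of 16 once the acyl carbon has become CH2OH. Reductive removal of the auxiliary (NaBH4, THF/H2O; the Weinreb amide is not reduced) gives the diol, and the fallback comes back to the route at 16.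

Further compounds
F1 | step 14 | seco-hydroxy phosphonate (cross-metathesis product of 5 and 18, C6=C7 alkene) | OC[C@@H]1O[C@]1(C)CC=C[C@@H](CO[Si](CC)(CC)CC)[C@@H](O)CC[C@@H](C)[C@H](O[Si](CC)(CC)CC)C(=O)C(C(C)C)P(=O)(OCC)OCC
F2 | step 14 | dihydro seco-hydroxy phosphonate | OC[C@@H]1O[C@]1(C)CCC[C@@H](CO[Si](CC)(CC)CC)[C@@H](O)CC[C@@H](C)[C@H](O[Si](CC)(CC)CC)C(=O)C(C(C)C)P(=O)(OCC)OCC
F3 | step 14 | seco-aldehyde phosphonate | O=C[C@@H]1O[C@]1(C)CCC[C@@H](CO[Si](CC)(CC)CC)[C@@H](O)CC[C@@H](C)[C@H](O[Si](CC)(CC)CC)C(=O)C(C(C)C)P(=O)(OCC)OCC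
F4 | step 13 | C9 trimethylsilyl ether of 17 | C=C[C@@H](CO[Si](CC)(CC)CC)[C@@H](O[Si](C)(C)C)CC[C@@H](C)[C@H](O[Si](CC)(CC)CC)C(=O)N(C)OC
F5 | step 13 | isobutyl ketone | C=C[C@@H](CO[Si](CC)(CC)CC)[C@@H](O[Si](C)(C)C)CC[C@@H](C)[C@H](O[Si](CC)(CC)CC)C(=O)CC(C)C
F6 | step 13 | dicyclohexylboron enolate of F5 | C=C[C@@H](CO[Si](CC)(CC)CC)[C@@H](O[Si](C)(C)C)CC[C@@H](C)[C@H](O[Si](CC)(CC)CC)C(OB(C1CCCCC1)C1CCCCC1)=CC(C)C
F7 | step 13 | aldol adduct (C2 carbinol) | C=C[C@@H](CO[Si](CC)(CC)CC)[C@@H](O[Si](C)(C)C)CC[C@@H](C)[C@H](O[Si](CC)(CC)CC)C(=O)C(C(C)C)C(O)[C@@H]1O[C@]1(C)CC=C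
F8 | step 13 | C2 mesylate of F7 | C=C[C@@H](CO[Si](CC)(CC)CC)[C@@H](O[Si](C)(C)C)CC[C@@H](C)[C@H](O[Si](CC)(CC)CC)C(=O)C(C(C)C)C(OS(C)(=O)=O)[C@@H]1O[C@]1(C)CC=C
F9 | step 13 | C9 trimethylsilyl ether of 19 | C=C[C@@H](CO[Si](CC)(CC)CC)[C@@H](O[Si](C)(C)C)CC[C@@H](C)[C@H](O[Si](CC)(CC)CC)C(=O)/C(C(C)C)=C/[C@@H]1O[C@]1(C)CC=C
F10 | step 10 | α-vinyl syn-aldol adduct with the (R)-benzyloxazolidinone | C=C[C@@H](C(=O)N1[C@H](Cc2ccccc2)COC1=O)[C@@H](O)CC[C@@H](C)[C@H](O[Si](CC)(CC)CC)C(=O)N(C)OC
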